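## Structural features

Mururin C is a fully aromatic 2-arylbenzofuran without any stereocentre. The benzo ring (ring A) is fused to the furan through C3a and C7a; it carries a methoxy group at C7, next to the ring oxygen O1, and a 3-hydroxypropyl chain at C5, para to O1. The furan carries a 3,4-dihydroxy-5-methoxyphenyl group (ring B) at C2 and a formyl group at C3. The fragile elements are the free catechol of ring B (sensitive to base and oxidants), the aldehyde on an electron-rich heteroarene and, during the synthesis, every acid-labile mask used for them. The real difficulty is the fully substituted furan: C2 and C3 must receive two different carbon substituents with unambiguous regiochemistry, C3 at the aldehyde oxidation level, on a ring A that has only one free position ortho to its phenol oxygen. Stereochemistry arises only in passing: in the 2,3-dihydrobenzofuran of the plan the adjacent centres C2 and C3 are made together and erased together on aromatisation. The key step uses the fact that C2 is bonded only to ring B, O1 and C3 and can therefore arrive as a single benzylic ylide carbon, whereas O1, C7a, C3a and C3 (its formyl carbon held as an acetal) make up an ortho-quinone methide of ring A.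

## Logic of the disconnections

18 to 17. No skeletal bond is cut. The aldehyde is returned to a dimethyl acetal, the two catechol hydroxyls to methoxymethyl ethers and the primary alcohol to a silyl ether. All four masks are acid-labile, so one hydrolytic operation should release them, and no earlier step has to tolerate a free catechol or aldehyde. The forward step demands only that 18 survives aqueous acid.

17 to 16. The C2=C3 double bond is saturated. With C2 and C3 tetrahedral, the furan ring can be assembled by polar bond formation instead of arene chemistry. The forward dehydrogenation must take the C2 hydrogen (benzylic to ring B and alpha to O1) in preference to the benzylic CH2 of the side chain and must leave the acetals alone.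

16 to 7 and 12. The C2–C3 and O1–C2 bonds are cut, which removes the furan ring and both stereocentres at once. C2 stays with ring B as the benzylic carbon of 12, which reacts after deprotonation as 14. O1, C7a, C3a and C3 stay with ring A as the transient 13, which is stored as 7; the two fragments meet in 15. The forward step must generate 13 and 14 in the same flask under one mild base and let them combine faster than either decays. The acetal carbon on C3 must stay a spectator.

7 to 4 and 5. The benzylic C3–S bond is cut. The sulfonyl group is only a base-releasable leaving group, and a benzylic hydroxyl is its simplest precursor. The forward exchange must ionise the benzylic position to 6 without ionising the neighbouring acetal or cleaving the silyl ether.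

4 to 2 and 3. The C3–C3a bond is cut, separating the two-carbon acetal aldehyde 3 from the arene. In 2 the position para to the hydroxyl is occupied and only one ortho position is free, so a phenoxide-directed hydroxyalkylation can give only the required regiochemistry. The demand is sufficient carbon nucleophilicity of the phenoxide towards a hydrated aldehyde.

2 to 1. The O–Si bond is cut. The demand is selective silylation of the primary alcohol in the presence of the phenol.

12 to 11. The benzylic C–S bond of the sulfonium centre is cut, leaving a benzylic bromide and a dialkyl sulfide. The forward alkylation is reversible and must be driven by precipitation of the salt.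

11 to 10. The C–Br bond is exchanged for C–OH. The bromination must be free of strong acid because of the methoxymethyl ethers.

10 to 9. The benzylic C–H bond is removed, returning to the aldehyde oxidation level, which is that of the commercial arene. The demand is trivial.

9 to 8. The two O–CH2 bonds of the methoxymethyl ethers are cut, giving commercial 8. Both catechol hydroxyls must be alkylated completely.

## Other disconnections considered

Alternative 1: The cut runs through ring A (C7–C6, C5–C4 and C4–C3a), so the benzo ring is built onto a finished furan that already carries ring B and the masked formyl group. In the forward key step the furyl(methoxy)carbene complex A1 would be heated with the silylated pentynol A2; alkyne insertion, CO insertion and electrocyclisation (Dötz benzannulation) would give the 4-hydroxy-7-methoxybenzofuran A3.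
- In its favour: the regiochemistry of terminal alkyne insertion places the chain at C5 and the carbene methoxy group at C7 predictably. The furan is aromatic from the start, so no dehydrogenation is needed, which is a point on which it is better than the chosen plan. The formyl carbon is carried as an acetal, as in the chosen plan (equal).
- Against it: A3 has a hydroxyl at C4 that the target lacks, and it would have to be removed by sulfonylation and reduction next to the hindered acetal. A1 itself requires a 2,3-disubstituted furan to be assembled and lithiated at its free alpha position before the carbene can be made. The carbene comes from stoichiometric Cr(CO)6, a zerovalent chromium reagent. The benzyl ethers would need a separate hydrogenolysis in the presence of the benzofuran and the aldehyde.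
- Comparison: structurally it introduces and then deletes an oxygen. Mechanistically it is well understood. In step count it would be clearly longer than the chosen plan.

Alternative 2: The cut is the same pair of bonds as in the chosen plan (C3–C3a and O1–C2), but as the 8–5' linkage of two phenylpropanoids. In the forward key step Ag2O would oxidise cinnamate A4 and 1 to phenoxyl radicals; carbon–carbon coupling and addition of the ring A phenol to the resulting quinone methide would give the trans-dihydrobenzofuran ester A5.
- In its favour: ring A needs no prior functionalisation and 1 is used unprotected, which is better than the chosen plan. The trans relationship is intrinsic (equal). A4 has both positions ortho to its phenol occupied and can couple only through C8 or oxygen.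
- Against it: cross-coupling of two different radicals competes with homocoupling of 1 and with 8–8 and 8–O coupling of A4, so selectivity would rest on statistics and excess reagent. A5 still needs dehydrogenation (equal to the chosen plan). Its ester must be reduced and re-oxidised to reach the aldehyde. The benzyl ether needs a separate cleavage, and A4 itself requires regioselective mono-benzylation of a catechol.
- Comparison: it has the fewest bond-forming operations, but the expected chemoselectivity is poorer and there are about three extra oxidation-state and protecting-group steps. The chosen plan delivers C3 already at the aldehyde level.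

Alternative 3: Only C3–C3a is cut; O1–C2 is made beforehand by an oxa-Michael addition that gives the aryloxyacrylate A6. In the forward key step Pd(OAc)2 with CF3CO2Ag as terminal oxidant would join the acrylate alpha carbon to the single free ortho C–H of the aryloxy ring, giving benzofuran ester A7. Divalent palladium is regenerated from zerovalent palladium by the silver salt.
- In its favour: the benzofuran is formed aromatic, with no stereochemistry and no dehydrogenation step. The regiochemistry is fixed because the other ortho position bears the methoxy group. No reactive intermediates have to be matched in time. On these three points it is better than the chosen plan, and it uses the same protecting groups (equal).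
- Against it: the ester needs two further redox steps to become the aldehyde. The strong acid released from the oxidant threatens the methoxymethyl and silyl ethers. Electron-rich arenes are prone to oxidative homocoupling under these conditions. The conjugate addition that makes A6 is expected to be slow, because the phenol is hindered and the acceptor carries an electron-rich aryl group at its beta carbon.
- Comparison: step economy is about equal. The chosen plan is preferred because it needs no noble metal or silver oxidant and carries the correct oxidation level at C3 from the start.

Key step: step 8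

Remarks on the chemistry:
- Compound 3 is sold as a 60 wt% aqueous solution and is used in that form in step 2.
- Compounds 4, 7, 15 and 16 are racemic and the SMILES show one enantiomer. The trans isomer of 16 is the (2S,3S)/(2R,3R) pair.
- Compound 6 is the O-protonated form of 13 and is drawn as its benzylic carbocation resonance form. It is assumed to be the species that the sulfinic acid captures in the acidic medium of step 3, whereas the neutral quinone methide 13 is formed only under base in step 8.
- The exocyclic alkene geometry of 13 is undefined and has no consequence.
- Abbreviations: MOM = methoxymethyl, TBS = tert-butyldimethylsilyl, DDQ = 2,3-dichloro-5,6-dicyano-1,4-benzoquinone, Boc2O = di-tert-butyl dicarbonate.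

## Route

Step 1
Reactants: 1 dihydroconiferyl alcohol
Product: 2 4-[3-(tert-butyldimethylsilyloxy)propyl]-2-methoxyphenol
Conditions: TBSCl (1.05 equiv), imidazole, CH2Cl2, 0 °C
Reagents that add atoms: tert-butyldimethylsilyl chloride, CC(C)(C)[Si](C)(C)Cl
Why: Chemoselective O-silylation; the unhindered primary alcohol should react faster than the phenol flanked by a methoxy group, and any aryl silyl ether formed reverts to 2 on brief K2CO3/MeOH treatment because aryl silyl ethers are far more base-labile than alkyl ones.

Step 2
Reactants: 2 4-[3-(tert-butyldimethylsilyloxy)propyl]-2-methoxyphenol; 3 2,2-dimethoxyacetaldehyde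
Product: 4 2-(1-hydroxy-2,2-dimethoxyethyl)-6-methoxy-4-[3-(tert-butyldimethylsilyloxy)propyl]phenol (racemic)
Conditions: 3 (60 wt% in H2O, 3 equiv), NaOH (0.5 equiv), H2O/1,4-dioxane, 55 °C, N2; then NH4Cl to pH 7
Reagents that add atoms: none
Why: Lederer–Manasse-type C-hydroxyalkylation of a phenoxide by an activated alpha,alpha-dialkoxy aldehyde; the para position is occupied and only one carbon ortho to the phenoxide oxygen is free, so the C3–C3a bond can form at one site only. The alkyl silyl ether and the acetal are stable to aqueous base, and the new carbinol centre is formed racemic and is destroyed later.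

Step 3
Reactants: 4 2-(1-hydroxy-2,2-dimethoxyethyl)-6-methoxy-4-[3-(tert-butyldimethylsilyloxy)propyl]phenol; 5 sodium 4-methylbenzenesulfinate
Product: 7 2-[2,2-dimethoxy-1-(4-methylphenylsulfonyl)ethyl]-6-methoxy-4-[3-(tert-butyldimethylsilyloxy)propyl]phenol (racemic), via ortho-hydroxybenzylic cation 6 (not isolated)
Conditions: 5 (2.0 equiv), HCl (4 M in dioxane, 1.8 equiv), MgSO4, CH2Cl2, 0 °C to rt
Reagents that add atoms: none
Why: Acid-promoted substitution of an ortho-hydroxybenzyl alcohol by sulfinic acid, the known route to 2-(1-sulfonylalkyl)phenols: protonation and loss of water give cation 6, which the ortho hydroxyl stabilises as an O-protonated quinone methide and which the sulfinic acid captures through sulfur. Sulfinate is kept in excess over HCl so that the anhydrous medium is never more acidic than the sulfinic acid, which a primary silyl ether and an acetal deactivated by its electron-poor neighbouring carbon should tolerate. The stereocentre is racemic and is lost in step 8.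

Step 4
Reactants: 8 5-hydroxyvanillin (3,4-dihydroxy-5-methoxybenzaldehyde)
Product: 9 3-methoxy-4,5-bis(methoxymethoxy)benzaldehyde
Conditions: MOMCl (2.6 equiv), iPr2NEt, CH2Cl2, 0 °C to rt
Reagents that add atoms: chloromethyl methyl ether, COCCl
Why: Williamson-type O-alkylation of both catechol hydroxyls by a highly reactive alpha-chloro ether under amine base; standard for catechol aldehydes.

Step 5
Reactants: 9 3-methoxy-4,5-bis(methoxymethoxy)benzaldehyde
Product: 10 [3-methoxy-4,5-bis(methoxymethoxy)phenyl]methanol
Conditions: NaBH4, MeOH, 0 °C
Reagents that add atoms: none
Why: Hydride reduction of an aryl aldehyde; the methoxymethyl acetals are inert to borohydride.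

Step 6
Reactants: 10 [3-methoxy-4,5-bis(methoxymethoxy)phenyl]methanol
Product: 11 5-(bromomethyl)-1-methoxy-2,3-bis(methoxymethoxy)benzene
Conditions: CBr4, PPh3, CH2Cl2, 0 °C
Reagents that add atoms: carbon tetrabromide, BrC(Br)(Br)Br
Why: Appel bromination; substitution of the alkoxyphosphonium ion by bromide proceeds without free HBr, so the acid-labile methoxymethyl ethers should survive. The bromide is passed through a short silica plug and used at once.

Step 7
Reactants: 11 5-(bromomethyl)-1-methoxy-2,3-bis(methoxymethoxy)benzene
Product: 12 [3-methoxy-4,5-bis(methoxymethoxy)benzyl]dimethylsulfonium bromide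
Conditions: Me2S (5 equiv), acetone, rt, dark; salt collected by filtration
Reagents that add atoms: dimethyl sulfide, CSC
Why: SN2 S-alkylation of a dialkyl sulfide by an activated benzylic bromide; precipitation of the salt from acetone drives the reversible alkylation to completion.

Step 8
Reactants: 7 2-[2,2-dimethoxy-1-(4-methylphenylsulfonyl)ethyl]-6-methoxy-4-[3-(tert-butyldimethylsilyloxy)propyl]phenol; 12 [3-methoxy-4,5-bis(methoxymethoxy)benzyl]dimethylsulfonium bromide
Product: 16 trans-2-[3-methoxy-4,5-bis(methoxymethoxy)phenyl]-3-(dimethoxymethyl)-7-methoxy-5-[3-(tert-butyldimethylsilyloxy)propyl]-2,3-dihydrobenzofuran (racemic), via ortho-quinone methide 13 (not isolated), via benzylic sulfonium ylide 14 (not isolated), via phenoxide sulfonium betaine 15 (not isolated)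
Conditions: 12 (2.0 equiv), Cs2CO3 (4.0 equiv), CH2Cl2/MeCN, 0 °C; 7 added slowly; then rt
Reagents that add atoms: none
Why: Cs2CO3 deprotonates the phenol of 7 and the phenoxide expels 4-methylbenzenesulfinate in an E1cB-type 1,4-elimination to give quinone methide 13, while the same base converts 12 into the aryl-stabilised ylide 14. The ylide carbon adds to the exocyclic carbon of 13 (C2–C3 bond), which restores the aromaticity of ring A and gives betaine 15. The phenoxide oxygen of 15 then displaces dimethyl sulfide from the benzylic carbon with inversion (O1–C2 bond), a 5-exo-tet closure of the dihydrofuran ring. The closest known reaction type is the [4+1] annulation of ortho-quinone methides released from 2-(1-sulfonylalkyl)phenols with sulfonium ylides, which gives trans-2,3-dihydrobenzofurans; benzylic sulfonium ylides are established one-carbon partners in the related epoxidation, aziridination and cyclopropanation reactions. C3 is set in the conjugate addition and C2 in the displacement, and only their relative configuration matters: the betaine can equilibrate by reversible addition and by reversible deprotonation at its sulfonium-bearing carbon, and the diastereomer whose closure places ring B and the dimethoxymethyl group on opposite faces of the forming ring should cyclise faster, so the trans isomer is expected under substrate control. No absolute control is exerted or needed, because both centres vanish in step 9. The selectivity the step needs is chemoselectivity: 14 must intercept 13 before 13 dimerises or tautomerises and before 14 rearranges or is alkylated. This is secured by releasing 13 slowly into an excess of 12 and base, by the higher acidity of the benzylic over the S-methyl hydrogens of 12, by the exocyclic carbon of 13 being its only soft electrophilic site, and by the inertness of the acetal, the methoxymethyl ethers and the silyl ether to carbonate.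

Step 9
Reactants: 16 trans-2-[3-methoxy-4,5-bis(methoxymethoxy)phenyl]-3-(dimethoxymethyl)-7-methoxy-5-[3-(tert-butyldimethylsilyloxy)propyl]-2,3-dihydrobenzofuran
Product: 17 2-[3-methoxy-4,5-bis(methoxymethoxy)phenyl]-3-(dimethoxymethyl)-7-methoxy-5-[3-(tert-butyldimethylsilyloxy)propyl]benzofuran
Conditions: DDQ (1.3 equiv), anhydrous 1,4-dioxane, 80 °C
Reagents that add atoms: none
Why: Quinone dehydrogenation of a 2-aryl-2,3-dihydrobenzofuran, a known aromatisation; hydride abstraction should occur at C2, where the cation is stabilised by O1 and the electron-rich ring B, and loss of the C3 proton gives the furan. Both stereocentres are removed, so any cis isomer from step 8 converges on 17; a small excess of oxidant limits attack at the side-chain CH2.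

Step 10
Reactants: 17 2-[3-methoxy-4,5-bis(methoxymethoxy)phenyl]-3-(dimethoxymethyl)-7-methoxy-5-[3-(tert-butyldimethylsilyloxy)propyl]benzofuran
Product: 18 Mururin C, 2-(3,4-dihydroxy-5-methoxyphenyl)-5-(3-hydroxypropyl)-7-methoxybenzofuran-3-carbaldehyde
Conditions: 3 M HCl (aq)/THF/MeOH, 45 °C, N2
Reagents that add atoms: water, O
Why: One-pot acid hydrolysis of the dimethyl acetal (its oxocarbenium ion is stabilised by the benzofuran), of both methoxymethyl acetals and of the primary silyl ether. Methanol traps the released formaldehyde, the inert atmosphere protects the catechol, and the aldehyde, benzofuran and catechol of 18 are stable to acid.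

## Compound list

1 | dihydroconiferyl alcohol, 4-(3-hydroxypropyl)-2-methoxyphenol | COc1cc(CCCO)ccc1O | starting material
2 | 4-[3-(tert-butyldimethylsilyloxy)propyl]-2-methoxyphenol | COc1cc(CCCO[Si](C)(C)C(C)(C)C)ccc1O | intermediate
3 | 2,2-dimethoxyacetaldehyde | COC(OC)C=O | starting material
4 | 2-(1-hydroxy-2,2-dimethoxyethyl)-6-methoxy-4-[3-(tert-butyldimethylsilyloxy)propyl]phenol (racemic, one enantiomer drawn) | COC(OC)[C@H](O)c1cc(CCCO[Si](C)(C)C(C)(C)C)cc(OC)c1O | intermediate
5 | sodium 4-methylbenzenesulfinate | Cc1ccc(S(=O)[O-])cc1.[Na+] | starting material
6 | 1-{2-hydroxy-3-methoxy-5-[3-(tert-butyldimethylsilyloxy)propyl]phenyl}-2,2-dimethoxyethylium (ortho-hydroxybenzylic cation, the O-protonated form of 13, not isolated) | COC(OC)[CH+]c1cc(CCCO[Si](C)(C)C(C)(C)C)cc(OC)c1O | intermediate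
7 | 2-[2,2-dimethoxy-1-(4-methylphenylsulfonyl)ethyl]-6-methoxy-4-[3-(tert-butyldimethylsilyloxy)propyl]phenol (racemic, one enantiomer drawn) | COC(OC)[C@H](c1cc(CCCO[Si](C)(C)C(C)(C)C)cc(OC)c1O)S(=O)(=O)c1ccc(C)cc1 | intermediate
8 | 5-hydroxyvanillin, 3,4-dihydroxy-5-methoxybenzaldehyde | COc1cc(C=O)cc(O)c1O | starting material
9 | 3-methoxy-4,5-bis(methoxymethoxy)benzaldehyde | COc1cc(C=O)cc(OCOC)c1OCOC | intermediate
10 | [3-methoxy-4,5-bis(methoxymethoxy)phenyl]methanol | COc1cc(CO)cc(OCOC)c1OCOC | intermediate
11 | 5-(bromomethyl)-1-methoxy-2,3-bis(methoxymethoxy)benzene | COc1cc(CBr)cc(OCOC)c1OCOC | intermediate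
12 | [3-methoxy-4,5-bis(methoxymethoxy)benzyl]dimethylsulfonium bromide | C[S+](C)Cc1cc(OC)c(OCOC)c(OCOC)c1.[Br-] | intermediate
13 | 6-(2,2-dimethoxyethylidene)-2-methoxy-4-[3-(tert-butyldimethylsilyloxy)propyl]cyclohexa-2,4-dien-1-one (ortho-quinone methide, not isolated, alkene geometry undefined) | COC(OC)C=C1C=C(CCCO[Si](C)(C)C(C)(C)C)C=C(OC)C1=O | intermediate
14 | dimethylsulfonium [3-methoxy-4,5-bis(methoxymethoxy)phenyl]methylide (not isolated) | C[S+](C)[CH-]c1cc(OC)c(OCOC)c(OCOC)c1 | intermediate
15 | 2-{3,3-dimethoxy-1-(dimethylsulfonio)-1-[3-methoxy-4,5-bis(methoxymethoxy)phenyl]propan-2-yl}-6-methoxy-4-[3-(tert-butyldimethylsilyloxy)propyl]phenolate (zwitterion, not isolated; diastereomer that closes to trans-16, racemic, one enantiomer drawn) | COC(OC)[C@@H](c1cc(CCCO[Si](C)(C)C(C)(C)C)cc(OC)c1[O-])[C@H](c1cc(OC)c(OCOC)c(OCOC)c1)[S+](C)C | intermediate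
16 | trans-2-[3-methoxy-4,5-bis(methoxymethoxy)phenyl]-3-(dimethoxymethyl)-7-methoxy-5-[3-(tert-butyldimethylsilyloxy)propyl]-2,3-dihydrobenzofuran (racemic, (2S,3S) enantiomer drawn) | COC(OC)[C@@H]1[C@@H](c2cc(OC)c(OCOC)c(OCOC)c2)Oc2c(OC)cc(CCCO[Si](C)(C)C(C)(C)C)cc21 | intermediate
17 | 2-[3-methoxy-4,5-bis(methoxymethoxy)phenyl]-3-(dimethoxymethyl)-7-methoxy-5-[3-(tert-butyldimethylsilyloxy)propyl]benzofuran | COC(OC)c1c(-c2cc(OC)c(OCOC)c(OCOC)c2)oc2c(OC)cc(CCCO[Si](C)(C)C(C)(C)C)cc12 | intermediate
18 | Mururin C, 2-(3,4-dihydroxy-5-methoxyphenyl)-5-(3-hydroxypropyl)-7-methoxybenzofuran-3-carbaldehyde | COc1cc(-c2oc3c(OC)cc(CCCO)cc3c2C=O)cc(O)c1O | target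

## Step count and least certain steps

Total: 10 steps. Longest linear sequence: 7 steps (steps 4, 5, 6, 7, 8, 9 and 10, from 8 to 18). The ring A branch is 3 steps (steps 1 to 3) before the convergent step 8.

Step 8 (key step). The most likely failure is loss of chemoselectivity. Decay of the semi-stabilised ylide (Sommelet–Hauser rearrangement through the S-methyl ylide, or self-alkylation), O-benzylation of the phenoxide by the sulfonium salt, or tautomerisation and dimerisation of the quinone methide could outrun the conjugate addition. The fallback brings C2 in at the carbonyl oxidation level by umpolung. It sets out from 7 and 9. A thiazolium-derived carbene (3-benzyl-5-(2-hydroxyethyl)-4-methylthiazolium chloride, Cs2CO3, THF) should convert 9 into its Breslow intermediate, which adds to the quinone methide 13 released from 7 by the same base. This is a known carbene-catalysed acylation of ortho-quinone methides (Stetter-type), and it would give the ketone 2-{2-hydroxy-3-methoxy-5-[3-(tert-butyldimethylsilyloxy)propyl]phenyl}-3,3-dimethoxy-1-[3-methoxy-4,5-bis(methoxymethoxy)phenyl]propan-1-one F1. Warming F1 with pyridinium 4-toluenesulfonate in toluene over molecular sieves should close the phenol onto the ketone and dehydrate the hemiketal, the classical cyclodehydration to a benzofuran. The fallback returns to the route at 17 and makes step 9 unnecessary.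

Step 3. The most likely failure is acid-induced loss of the silyl ether, or ionisation of the acetal with capture by the neighbouring phenol, competing with the formation of cation 6, which the beta-alkoxy groups slow down. The fallback replaces the acidic ionisation by an anionic release of the neutral quinone methide. It sets out from 4. Phenol-selective acylation (Boc2O, catalytic 4-(dimethylamino)pyridine, CH2Cl2, 0 °C) should give tert-butyl 2-(1-hydroxy-2,2-dimethoxyethyl)-6-methoxy-4-[3-(tert-butyldimethylsilyloxy)propyl]phenyl carbonate F2. Treating F2 with 5 and a catalytic amount of 1,8-diazabicyclo[5.4.0]undec-7-ene in DMF should move the carbonate to the benzylic oxygen; the freed phenoxide expels tert-butyl carbonate to give 13, and sulfinate adds to its exocyclic carbon. This is the known anionic generation of ortho-quinone methides by carbonate migration and elimination. After a cold acetic acid quench and buffered work-up the fallback returns to the route at 7 without any strong acid.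

Step 2. The most likely failure is slow or incomplete C–C bond formation, because the aldehyde is largely hydrated and the phenoxide carbon is only moderately nucleophilic. Prolonged heating would then favour condensation of 4 with a second phenoxide and air oxidation. The fallback replaces the phenoxide carbon nucleophile by an aryllithium. It sets out from 2. Bromination ortho to the hydroxyl (N-bromosuccinimide, catalytic diisopropylamine, CH2Cl2, 0 °C) should give 2-bromo-6-methoxy-4-[3-(tert-butyldimethylsilyloxy)propyl]phenol F3. Deprotonation and bromine–lithium exchange (n-BuLi, 2.2 equiv, THF, −78 °C), followed by addition of 3 that has been freed from water by extraction and distillation, returns to the route at 4.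

Step 9. The most likely failure is competing hydride abstraction at the side-chain CH2 para to O1, or loss of the acetal under the acidity of the hydroquinone formed, giving over-oxidised or mixed material. The fallback moves the dehydrogenation to an enolisable aldehyde. It sets out from 16. Selective transacetalisation (pyridinium 4-toluenesulfonate, wet acetone, 40 °C), under which aryl methoxymethyl ethers and the primary silyl ether are expected to persist, should give trans-2-[3-methoxy-4,5-bis(methoxymethoxy)phenyl]-7-methoxy-5-[3-(tert-butyldimethylsilyloxy)propyl]-2,3-dihydrobenzofuran-3-carbaldehyde F4. Dehydrogenation of F4 through its enol with 2-iodoxybenzoic acid in DMSO at 50 to 60 °C, the known alpha,beta-dehydrogenation of aldehydes, here driven by aromatisation, should give 2-[3-methoxy-4,5-bis(methoxymethoxy)phenyl]-7-methoxy-5-[3-(tert-butyldimethylsilyloxy)propyl]benzofuran-3-carbaldehyde F5. F5 under the conditions of step 10 returns to the route at 18.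

## Further compounds

F1 | step 8 | 2-{2-hydroxy-3-methoxy-5-[3-(tert-butyldimethylsilyloxy)propyl]phenyl}-3,3-dimethoxy-1-[3-methoxy-4,5-bis(methoxymethoxy)phenyl]propan-1-one (racemic, one enantiomer drawn) | COC(OC)[C@H](C(=O)c1cc(OC)c(OCOC)c(OCOC)c1)c1cc(CCCO[Si](C)(C)C(C)(C)C)cc(OC)c1O
F2 | step 3 | tert-butyl 2-(1-hydroxy-2,2-dimethoxyethyl)-6-methoxy-4-[3-(tert-butyldimethylsilyloxy)propyl]phenyl carbonate (racemic, one enantiomer drawn) | COC(OC)[C@H](O)c1cc(CCCO[Si](C)(C)C(C)(C)C)cc(OC)c1OC(=O)OC(C)(C)C
F3 | step 2 | 2-bromo-6-methoxy-4-[3-(tert-butyldimethylsilyloxy)propyl]phenol | COc1cc(CCCO[Si](C)(C)C(C)(C)C)cc(Br)c1O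
F4 | step 9 | trans-2-[3-methoxy-4,5-bis(methoxymethoxy)phenyl]-7-methoxy-5-[3-(tert-butyldimethylsilyloxy)propyl]-2,3-dihydrobenzofuran-3-carbaldehyde (racemic, one enantiomer drawn) | O=C[C@@H]1[C@@H](c2cc(OC)c(OCOC)c(OCOC)c2)Oc2c(OC)cc(CCCO[Si](C)(C)C(C)(C)C)cc21
F5 | step 9 | 2-[3-methoxy-4,5-bis(methoxymethoxy)phenyl]-7-methoxy-5-[3-(tert-butyldimethylsilyloxy)propyl]benzofuran-3-carbaldehyde | O=Cc1c(-c2cc(OC)c(OCOC)c(OCOC)c2)oc2c(OC)cc(CCCO[Si](C)(C)C(C)(C)C)cc12
A1 | alternative 1 | pentacarbonyl{[5-(3,4-bis(benzyloxy)-5-methoxyphenyl)-4-(dimethoxymethyl)furan-2-yl](methoxy)methylidene}chromium | COC(=[Cr](=C=O)(=C=O)(=C=O)(=C=O)=C=O)c1cc(C(OC)OC)c(-c2cc(OC)c(OCc3ccccc3)c(OCc3ccccc3)c2)o1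
A2 | alternative 1 | tert-butyldimethyl(pent-4-yn-1-yloxy)silane | C#CCCCO[Si](C)(C)C(C)(C)C
A3 | alternative 1 | 2-[3,4-bis(benzyloxy)-5-methoxyphenyl]-3-(dimethoxymethyl)-7-methoxy-5-[3-(tert-butyldimethylsilyloxy)propyl]benzofuran-4-ol | COc1cc(CCCO[Si](C)(C)C(C)(C)C)c(O)c2c(C(OC)OC)c(-c3cc(OC)c(OCc4ccccc4)c(OCc4ccccc4)c3)oc12
A4 | alternative 2 | methyl (E)-3-[3-(benzyloxy)-4-hydroxy-5-methoxyphenyl]prop-2-enoate | COC(=O)/C=C/c1cc(OC)c(O)c(OCc2ccccc2)c1
A5 | alternative 2 | methyl trans-2-(3-benzyloxy-4-hydroxy-5-methoxyphenyl)-5-(3-hydroxypropyl)-7-methoxy-2,3-dihydrobenzofuran-3-carboxylate (racemic, one enantiomer drawn) | COC(=O)[C@@H]1[C@@H](c2cc(OC)c(O)c(OCc3ccccc3)c2)Oc2c(OC)cc(CCCO)cc21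
A6 | alternative 3 | methyl 3-{2-methoxy-4-[3-(tert-butyldimethylsilyloxy)propyl]phenoxy}-3-[3-methoxy-4,5-bis(methoxymethoxy)phenyl]prop-2-enoate (alkene geometry undefined) | COC(=O)C=C(Oc1ccc(CCCO[Si](C)(C)C(C)(C)C)cc1OC)c1cc(OC)c(OCOC)c(OCOC)c1
A7 | alternative 3 | methyl 2-[3-methoxy-4,5-bis(methoxymethoxy)phenyl]-7-methoxy-5-[3-(tert-butyldimethylsilyloxy)propyl]benzofuran-3-carboxylate | COC(=O)c1c(-c2cc(OC)c(OCOC)c(OCOC)c2)oc2c(OC)cc(CCCO[Si](C)(C)C(C)(C)C)cc12
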